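**Retrosynthetic overview**
1. Ester C–O bond: target ⇒ core triol + (2S,3R)-2,3-dimethyloxirane-2-carboxylic acid, the acid made in one step by asymmetric epoxidation of tiglic acid.
2. cis-Diol ⇒ α-face dihydroxylation of the ring-A alkene; hydroxyisopropyl enone ⇒ acetone aldol, then dehydrogenation of the bicyclic ketone.
3. Ring A (formed last) ⇒ ring-closing metathesis of a butenyl/isopropenyl cyclohexanone.
4. Ring B ⇒ one-carbon ring expansion of an α-quaternary cyclopentanone in which the quaternary carbon undergoes the 1,2-shift, moving C=O from α to β of the methyl-bearing stereocentre.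
5. Cyclopentanone ⇒ 2-methylcyclopent-2-enone + isopropenyl-MgBr (asymmetric conjugate addition) + 4-iodobut-1-ene (enolate alkylation). Ring order: five-membered ring bought → ring B by expansion → ring A by RCM; the oxirane is made separately.

Assumption: for the two chiral catalysts the ligand enantiomer that gives the drawn configuration is used; "C5, C7, C8, C9, C10" in the text are eudesmane numbers (C10 = methyl-bearing ring-fusion carbon, C5 = ring-fusion CH, C8 = ring ketone).

**Step 1**
Reactants: 1 2-methylcyclopent-2-en-1-one; 2 isopropenylmagnesium bromide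
Product: 4 (S)-trimethyl{[2-methyl-3-(prop-1-en-2-yl)cyclopent-1-en-1-yl]oxy}silane, via magnesium enolate 3 (not isolated)
Conditions: Cu(OTf)2 (4 mol%), chiral NHC ligand (from imidazolinium salt, 5 mol%), Et2O, −30 °C; then TMSCl, DMPU, −30 → 0 °C
Reagents that add atoms: chlorotrimethylsilane C[Si](C)(C)Cl
Why: Cu–NHC-catalysed asymmetric conjugate addition of a Grignard reagent to an α-substituted cyclic enone, in which the chiral Cu(I) complex delivers isopropenyl to one face of the β-carbon (sets C5, 3S) and O-silylation of the magnesium enolate fixes the enolate regiochemistry.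

**Step 2**
Reactants: 4 (S)-trimethyl{[2-methyl-3-(prop-1-en-2-yl)cyclopent-1-en-1-yl]oxy}silane; 5 4-iodobut-1-ene
Product: 7 (2S,3S)-2-(but-3-en-1-yl)-2-methyl-3-(prop-1-en-2-yl)cyclopentan-1-one, via lithium enolate 6 (not isolated)
Conditions: MeLi, THF, 0 °C; then HMPA, 5, −78 → 0 °C
Reagents that add atoms: none
Why: MeLi cleavage of the silyl enol ether gives the regiodefined tetrasubstituted lithium enolate, whose SN2 C-alkylation occurs anti to the neighbouring isopropenyl group and so sets the quaternary centre C10 (methyl cis, butenyl trans to isopropenyl).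

**Step 3**
Reactants: 7 (2S,3S)-2-(but-3-en-1-yl)-2-methyl-3-(prop-1-en-2-yl)cyclopentan-1-one
Product: 11 (3R,4S)-3-(but-3-en-1-yl)-3-methyl-4-(prop-1-en-2-yl)cyclohexan-1-one, via dibromomethyl alkoxide 8 (not isolated), via carbenoid 9 (not isolated), via lithium enolate 10 (not isolated)
Conditions: CH2Br2, LDA, THF, −78 °C; then n-BuLi (1.2 equiv), −95 → −20 °C; H2O
Reagents that add atoms: dibromomethane BrCBr
Why: Taguchi–Yamamoto–Nozaki β-oxido carbenoid ring enlargement, in which LiCHBr2 adds to the ketone, Br/Li exchange gives the carbenoid and the more substituted (quaternary) α-carbon migrates with retention, so the carbonyl ends β to the quaternary stereocentre and neither stereocentre is touched.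

**Step 4**
Reactants: 11 (3R,4S)-3-(but-3-en-1-yl)-3-methyl-4-(prop-1-en-2-yl)cyclohexan-1-one
Product: 12 (4aR,8aR)-5,8a-dimethyl-3,4,4a,7,8,8a-hexahydronaphthalen-2(1H)-one
Conditions: Grubbs II (3 mol%), CH2Cl2, 40 °C
Reagents that add atoms: none
Why: Ring-closing olefin metathesis of the terminal and 1,1-disubstituted alkenes closes ring A as a trisubstituted cyclohexene, with the trans ring fusion already fixed by the two existing stereocentres.

**Step 5**
Reactants: 12 (4aR,8aR)-5,8a-dimethyl-3,4,4a,7,8,8a-hexahydronaphthalen-2(1H)-one; 13 acetone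
Product: 15 (4aR,8aR)-3-(2-hydroxypropan-2-yl)-5,8a-dimethyl-3,4,4a,7,8,8a-hexahydronaphthalen-2(1H)-one (C3 epimers), via lithium enolate 14 (not isolated)
Conditions: LDA, THF, −78 °C; acetone, −78 °C; AcOH
Reagents that add atoms: none
Why: Kinetic deprotonation takes the α-CH2 remote from the quaternary carbon (the other α-CH2 is neopentyl) and the enolate undergoes aldol addition to acetone, the new C7 centre being uncontrolled but removed in step 6.

**Step 6**
Reactants: 15 (4aR,8aR)-3-(2-hydroxypropan-2-yl)-5,8a-dimethyl-3,4,4a,7,8,8a-hexahydronaphthalen-2(1H)-one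
Product: 16 (4aR,8aR)-3-(2-hydroxypropan-2-yl)-5,8a-dimethyl-4a,7,8,8a-tetrahydronaphthalen-2(1H)-one
Conditions: IBX (2 equiv), 4-methoxypyridine N-oxide, DMSO, 25 → 50 °C
Reagents that add atoms: none
Why: IBX α,β-dehydrogenation of a ketone can only go towards C6–C7 because the other α-carbon is bonded to a quaternary carbon, and the tertiary alcohol and the isolated alkene are inert to IBX.

**Step 7**
Reactants: 16 (4aR,8aR)-3-(2-hydroxypropan-2-yl)-5,8a-dimethyl-4a,7,8,8a-tetrahydronaphthalen-2(1H)-one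
Product: 17 (4aR,5S,6R,8aR)-5,6-dihydroxy-3-(2-hydroxypropan-2-yl)-5,8a-dimethyl-4a,5,6,7,8,8a-hexahydronaphthalen-2(1H)-one
Conditions: OsO4 (5 mol%), NMO, acetone/H2O, 0 °C → rt
Reagents that add atoms: N-methylmorpholine N-oxide C[N+]1([O-])CCOCC1; water O
Why: Upjohn syn-dihydroxylation picks the electron-rich isolated trisubstituted alkene over the enone and attacks the α-face opposite the axial angular methyl group, which sets both carbinol centres (cis-diol, tertiary OH and secondary OH both α).

**Step 8**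
Reactants: 18 tiglic acid ((E)-2-methylbut-2-enoic acid)
Product: 19 (2S,3R)-2,3-dimethyloxirane-2-carboxylic acid
Conditions: WO2(acac)2 (5 mol%), chiral C2-symmetric bis-hydroxamic acid ligand (6 mol%), 30% aq H2O2 (1.5 equiv), NaOAc (0.3 equiv), CH2Cl2, 0 °C → rt
Reagents that add atoms: hydrogen peroxide OO
Why: Proposed new method: carboxylate-directed asymmetric epoxidation of an α,β-unsaturated acid, in which the tiglate anion binds the W(VI) η2-peroxo centre inside the chiral bis-hydroxamate pocket (as an allylic alkoxide does) and the peroxo oxygen is passed intramolecularly and suprafacially to one face of the trisubstituted C=C, so the E geometry fixes the cis-dimethyl relationship and the ligand enantiomer fixes (2S,3R); the closest known reaction types are the racemic tungstate/H2O2 epoxidation of α,β-unsaturated acids and the W–bis-hydroxamic acid asymmetric epoxidation of allylic alcohols.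

**Step 9**
Reactants: 19 (2S,3R)-2,3-dimethyloxirane-2-carboxylic acid; 17 (4aR,5S,6R,8aR)-5,6-dihydroxy-3-(2-hydroxypropan-2-yl)-5,8a-dimethyl-4a,5,6,7,8,8a-hexahydronaphthalen-2(1H)-one
Product: 21 (1S,2R,4aR,8aR)-1-hydroxy-7-(2-hydroxypropan-2-yl)-1,4a-dimethyl-6-oxo-1,2,3,4,4a,5,6,8a-octahydronaphthalen-2-yl (2S,3R)-2,3-dimethyloxirane-2-carboxylate, via mixed anhydride 20 (not isolated)
Conditions: 2,4,6-trichlorobenzoyl chloride, Et3N, THF, rt; then 17, DMAP, toluene, 40 °C
Reagents that add atoms: none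
Why: Yamaguchi esterification, in which DMAP transfers the epoxy-acyl group from the mixed anhydride to the only secondary hydroxyl while the two tertiary hydroxyls, the enone and the epoxide do not react and no stereocentre is touched.

**Compound list**
1 | 2-methylcyclopent-2-en-1-one | CC1=CCCC1=O | starting material
2 | isopropenylmagnesium bromide | CC(=C)[Mg]Br | starting material
3 | bromomagnesium (S)-2-methyl-3-(prop-1-en-2-yl)cyclopent-1-en-1-olate (magnesium enolate) | CC1=C(O[Mg]Br)CC[C@H]1C(C)=C | intermediate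
4 | (S)-trimethyl{[2-methyl-3-(prop-1-en-2-yl)cyclopent-1-en-1-yl]oxy}silane | CC1=C(O[Si](C)(C)C)CC[C@H]1C(C)=C | intermediate
5 | 4-iodobut-1-ene | C=CCCI | starting material
6 | lithium (S)-2-methyl-3-(prop-1-en-2-yl)cyclopent-1-en-1-olate (lithium enolate) | CC1=C(O[Li])CC[C@H]1C(C)=C | intermediate
7 | (2S,3S)-2-(but-3-en-1-yl)-2-methyl-3-(prop-1-en-2-yl)cyclopentan-1-one | C=CCC[C@]1(C)C(=O)CC[C@H]1C(C)=C | intermediate
8 | lithium (2S,3S)-2-(but-3-en-1-yl)-1-(dibromomethyl)-2-methyl-3-(prop-1-en-2-yl)cyclopentan-1-olate, C1 epimers (dibromomethyl alkoxide) | C=CCC[C@]1(C)C(O[Li])(C(Br)Br)CC[C@H]1C(C)=C | intermediate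
9 | lithium (2S,3S)-1-[bromo(lithio)methyl]-2-(but-3-en-1-yl)-2-methyl-3-(prop-1-en-2-yl)cyclopentan-1-olate, C1 epimers (carbenoid) | C=CCC[C@]1(C)C(O[Li])(C([Li])Br)CC[C@H]1C(C)=C | intermediate
10 | lithium (3S,4S)-3-(but-3-en-1-yl)-3-methyl-4-(prop-1-en-2-yl)cyclohex-1-en-1-olate (lithium enolate) | C=CCC[C@]1(C)C=C(O[Li])CC[C@H]1C(C)=C | intermediate
11 | (3R,4S)-3-(but-3-en-1-yl)-3-methyl-4-(prop-1-en-2-yl)cyclohexan-1-one | C=CCC[C@]1(C)CC(=O)CC[C@H]1C(C)=C | intermediate
12 | (4aR,8aR)-5,8a-dimethyl-3,4,4a,7,8,8a-hexahydronaphthalen-2(1H)-one | CC1=CCC[C@]2(C)CC(=O)CC[C@@H]12 | intermediate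
13 | acetone | CC(C)=O | starting material
14 | lithium (4aR,8aR)-5,8a-dimethyl-1,4,4a,7,8,8a-hexahydronaphthalen-2-olate (lithium enolate) | CC1=CCC[C@]2(C)CC(O[Li])=CC[C@@H]12 | intermediate
15 | (4aR,8aR)-3-(2-hydroxypropan-2-yl)-5,8a-dimethyl-3,4,4a,7,8,8a-hexahydronaphthalen-2(1H)-one, C3 epimers | CC1=CCC[C@]2(C)CC(=O)C(C(C)(C)O)C[C@@H]12 | intermediate
16 | (4aR,8aR)-3-(2-hydroxypropan-2-yl)-5,8a-dimethyl-4a,7,8,8a-tetrahydronaphthalen-2(1H)-one | CC1=CCC[C@]2(C)CC(=O)C(C(C)(C)O)=C[C@@H]12 | intermediate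
17 | (4aR,5S,6R,8aR)-5,6-dihydroxy-3-(2-hydroxypropan-2-yl)-5,8a-dimethyl-4a,5,6,7,8,8a-hexahydronaphthalen-2(1H)-one | O[C@@H]1CC[C@]2(C)CC(=O)C(C(C)(C)O)=C[C@H]2[C@]1(C)O | intermediate
18 | tiglic acid, (E)-2-methylbut-2-enoic acid | C/C=C(\C)C(=O)O | starting material
19 | (2S,3R)-2,3-dimethyloxirane-2-carboxylic acid | C[C@H]1O[C@]1(C)C(=O)O | intermediate
20 | (2S,3R)-2,3-dimethyloxirane-2-carboxylic 2,4,6-trichlorobenzoic anhydride (mixed anhydride) | C[C@H]1O[C@]1(C)C(=O)OC(=O)c1c(Cl)cc(Cl)cc1Cl | intermediate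
21 | (1S,2R,4aR,8aR)-1-hydroxy-7-(2-hydroxypropan-2-yl)-1,4a-dimethyl-6-oxo-1,2,3,4,4a,5,6,8a-octahydronaphthalen-2-yl (2S,3R)-2,3-dimethyloxirane-2-carboxylate | C[C@H]1O[C@]1(C)C(=O)O[C@@H]1CC[C@]2(C)CC(=O)C(C(C)(C)O)=C[C@H]2[C@]1(C)O | target

**Step count and risk**
Total steps: 9. Longest linear sequence: 8 (steps 1–7, then 9).

The three steps most likely to fail:

Step 8 (proposed new epoxidation; the acid may bind tungsten poorly or give low ee). The fallback uses known chemistry, sets out from 18 and comes back at 19. LiAlH4 (Et2O, 0 °C) reduces 18 to (E)-2-methylbut-2-en-1-ol F3. Sharpless asymmetric epoxidation (Ti(OiPr)4, D-(−)-diisopropyl tartrate, t-BuOOH, 4 Å MS, CH2Cl2, −20 °C) gives [(2R,3R)-2,3-dimethyloxiran-2-yl]methanol F4. RuCl3 (cat.)/NaIO4 (MeCN/CCl4/H2O) oxidises the primary alcohol to 19; the C2 label changes from R to S without any change in geometry.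

Step 3 (the carbenoid may enolise the ketone, or the CH2 carbon may migrate instead of the quaternary one). The fallback sets out from 7 and comes back at 11 through a cationic semipinacol shift instead of a carbenoid. (Phenylselanyl)methyllithium (from bis(phenylselanyl)methane and n-BuLi, THF, −78 °C) adds to 7 to give (2S,3S)-2-(but-3-en-1-yl)-2-methyl-1-[(phenylselanyl)methyl]-3-(prop-1-en-2-yl)cyclopentan-1-ol F2. TlOEt/CHCl3 (dichlorocarbene, Krief conditions) turns selenium into a leaving group, and the more substituted carbon shifts to give 11.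

Step 1 (alkenyl Grignard reagents are less proven than alkyl ones in this Cu-catalysed addition; ee or 1,4-selectivity may be low). The fallback sets out from 1 and comes back at 4. Rh(acac)(C2H4)2/BINAP-catalysed 1,4-addition of potassium isopropenyltrifluoroborate (toluene/H2O, 100 °C) gives (3R)-2-methyl-3-(prop-1-en-2-yl)cyclopentan-1-one F1 (C2 epimers; same spatial arrangement at the isopropenyl carbon as in 4). Thermodynamic silylation (TMSCl, NaI, Et3N, MeCN) then gives the more substituted silyl enol ether 4.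

**Further compounds**
F1 | step 1 | (3R)-2-methyl-3-(prop-1-en-2-yl)cyclopentan-1-one, C2 epimers | CC1C(=O)CC[C@H]1C(C)=C
F2 | step 3 | (2S,3S)-2-(but-3-en-1-yl)-2-methyl-1-[(phenylselanyl)methyl]-3-(prop-1-en-2-yl)cyclopentan-1-ol, C1 epimers | C=CCC[C@]1(C)C(O)(C[Se]c2ccccc2)CC[C@H]1C(C)=C
F3 | step 8 | (E)-2-methylbut-2-en-1-ol | C/C=C(\C)CO
F4 | step 8 | [(2R,3R)-2,3-dimethyloxiran-2-yl]methanol | C[C@H]1O[C@]1(C)CO
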